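**Retrosynthetic overview**
1. Target 27 ← bis-silyl acid 26 (desilylation) ← methyl ester 24 (Me3SnOH hydrolysis) ← 2-bromoenone 21 + (E)-heptenylstannane 23 (Stille coupling at C2).
2. Feature: in the carbocycle (C1 ketone, C2 heptenyl carbon, C3 hydroxymethyl carbon, C4 carbinol, C5 epoxide CH, C6 quaternary epoxide carbon) the C1 ketone beside the fully substituted C2=C3 alkene is a masked 2-bromocyclohex-2-enone. Cutting C1–C2 and C2–C3 removes the single atom C2 and leaves an epoxycyclopentanone that already holds C3–C6 and all three stereocentres.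
3. 21 ← trimethylsilyl enol ether 17 + bromoform 18 (dibromocarbene ring expansion); 17 ← epoxy ketone 12 by formaldehyde aldol and two silylations.
4. 12 ← enone 11 (anti Weitz–Scheffer epoxidation) ← (R)-silyloxy enone 9 + methyl methacrylate 10 (cross-metathesis) ← furfural 1 + allyl bromide 2 (Barbier, Piancatelli, isomerisation, lipase resolution).
5. Ring order: cyclopentenone (4π electrocyclisation), then oxirane, then the cyclohexenone by one-carbon enlargement of the five-membered ring.

Key step: step 12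

Remarks: TBS = tert-butyldimethylsilyl, TMS = trimethylsilyl. The lipase is assumed to acylate the (R)-alcohol of 6, the usual preference for 2-substituted 4-hydroxycyclopentenones. The aldol centre made in step 9 is drawn trans to the neighbouring silyloxy group; its configuration has no consequence because that carbon becomes sp2 in step 11.

**Step 1**
Reactants: 1 furfural; 2 allyl bromide
Product: 4 (±)-1-(furan-2-yl)but-3-en-1-ol, via allylzinc bromide 3 (not isolated)
Conditions: Zn dust, sat. aq. NH4Cl/THF, 0 °C to rt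
Reagents that add atoms: none
Why: Aqueous zinc Barbier allylation of an aromatic aldehyde; the carbinol centre is racemic and is destroyed in step 2.

**Step 2**
Reactants: 4 (±)-1-(furan-2-yl)but-3-en-1-ol
Product: 5 (±)-trans-4-hydroxy-5-(prop-2-enyl)cyclopent-2-en-1-one
Conditions: ZnCl2, dioxane/H2O, reflux
Reagents that add atoms: water, O
Why: Piancatelli rearrangement: ionisation of the furylcarbinol, addition of water at furan C5, ring opening to a hydroxypentadienyl cation and conrotatory 4π electrocyclisation, which sets the 4,5-trans relationship (racemic).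

**Step 3**
Reactants: 5 (±)-trans-4-hydroxy-5-(prop-2-enyl)cyclopent-2-en-1-one
Product: 6 (±)-4-hydroxy-2-(prop-2-enyl)cyclopent-2-en-1-one
Conditions: phosphate buffer (pH 8)/dioxane, 60 °C
Reagents that add atoms: water, O
Why: Base-mediated 1,3-transposition (dehydration to the 2-allylcyclopentadienone, then conjugate re-addition of water at the unsubstituted β-carbon) gives the thermodynamically preferred trisubstituted enone, as in rethrolone and prostaglandin-synthon chemistry.

**Step 4**
Reactants: 6 (±)-4-hydroxy-2-(prop-2-enyl)cyclopent-2-en-1-one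
Product: 7 (1R)-4-oxo-3-(prop-2-enyl)cyclopent-2-en-1-yl acetate
Conditions: immobilised Candida antarctica lipase B, vinyl acetate, MTBE, 30 °C, stopped near half conversion
Reagents that add atoms: vinyl acetate, CC(=O)OC=C
Why: Lipase kinetic resolution by irreversible transesterification; the (R)-alcohol should be acylated faster (Kazlauskas preference), and the unreacted (S)-alcohol is removed by chromatography, which fixes the future carbinol stereocentre.

**Step 5**
Reactants: 7 (1R)-4-oxo-3-(prop-2-enyl)cyclopent-2-en-1-yl acetate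
Product: 8 (4R)-4-hydroxy-2-(prop-2-enyl)cyclopent-2-en-1-one
Conditions: immobilised Candida antarctica lipase B, n-BuOH, MTBE, 35 °C
Reagents that add atoms: none
Why: Enzymatic alcoholysis removes the acetate under neutral conditions, which avoids base-induced elimination or racemisation of the 4-acyloxy enone and applies the same enantiopreference a second time.

**Step 6**
Reactants: 8 (4R)-4-hydroxy-2-(prop-2-enyl)cyclopent-2-en-1-one
Product: 9 (4R)-4-(TBS-oxy)-2-(prop-2-enyl)cyclopent-2-en-1-one
Conditions: TBSCl, imidazole, DMF, 0 °C to rt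
Reagents that add atoms: tert-butyldimethylsilyl chloride, CC(C)(C)[Si](C)(C)Cl
Why: Standard imidazole-promoted silylation of a secondary alcohol; the bulky ether later directs the epoxidation.

**Step 7**
Reactants: 9 (4R)-4-(TBS-oxy)-2-(prop-2-enyl)cyclopent-2-en-1-one; 10 methyl methacrylate
Product: 11 methyl (E)-4-[(3R)-3-(TBS-oxy)-5-oxocyclopent-1-en-1-yl]-2-methylbut-2-enoate
Conditions: methyl methacrylate (excess), second-generation Hoveyda–Grubbs catalyst (cat.), CH2Cl2, 40 °C
Reagents that add atoms: none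
Why: Olefin cross-metathesis of a terminal alkene with a 1,1-disubstituted acrylate that barely homodimerises; the trisubstituted enoate forms under thermodynamic control as the E isomer and the ring enone does not take part.

**Step 8**
Reactants: 11 methyl (E)-4-[(3R)-3-(TBS-oxy)-5-oxocyclopent-1-en-1-yl]-2-methylbut-2-enoate
Product: 12 methyl (E)-4-[(1S,4R,5S)-4-(TBS-oxy)-2-oxo-6-oxabicyclo[3.1.0]hexan-1-yl]-2-methylbut-2-enoate
Conditions: 30% aq. H2O2, NaOH (cat.), MeOH, −20 to 0 °C
Reagents that add atoms: hydrogen peroxide, OO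
Why: Weitz–Scheffer nucleophilic epoxidation; hydroperoxide adds to the ring β-carbon anti to the adjacent silyloxy group and the enolate closes on the same face, which sets both epoxide centres trans to the C4 oxygen, while the less electrophilic acyclic enoate is left alone.

**Step 9**
Reactants: 12 methyl (E)-4-[(1S,4R,5S)-4-(TBS-oxy)-2-oxo-6-oxabicyclo[3.1.0]hexan-1-yl]-2-methylbut-2-enoate; 13 formaldehyde
Product: 15 methyl (E)-4-[(1S,3R,4R,5S)-4-(TBS-oxy)-3-(hydroxymethyl)-2-oxo-6-oxabicyclo[3.1.0]hexan-1-yl]-2-methylbut-2-enoate, via lithium enolate of 12 14 (not isolated)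
Conditions: LiHMDS, THF, −78 °C; CH2O (monomer in THF, from cracked paraformaldehyde), −78 °C; AcOH quench
Reagents that add atoms: none
Why: Aldol addition of a kinetic lithium enolate to formaldehyde; the quaternary C1 leaves C3 as the only enolisable position, E1cB loss of the β-silyloxide should be slow at −78 °C, and formaldehyde is expected to enter anti to the C4 silyloxy group.

**Step 10**
Reactants: 15 methyl (E)-4-[(1S,3R,4R,5S)-4-(TBS-oxy)-3-(hydroxymethyl)-2-oxo-6-oxabicyclo[3.1.0]hexan-1-yl]-2-methylbut-2-enoate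
Product: 16 methyl (E)-4-[(1S,3R,4R,5S)-4-(TBS-oxy)-3-(TBS-oxymethyl)-2-oxo-6-oxabicyclo[3.1.0]hexan-1-yl]-2-methylbut-2-enoate
Conditions: TBSCl, imidazole, CH2Cl2, 0 °C
Reagents that add atoms: tert-butyldimethylsilyl chloride, CC(C)(C)[Si](C)(C)Cl
Why: Mild silylation of the primary alcohol caps the β-hydroxy ketone before it can dehydrate or undergo retro-aldol cleavage.

**Step 11**
Reactants: 16 methyl (E)-4-[(1S,3R,4R,5S)-4-(TBS-oxy)-3-(TBS-oxymethyl)-2-oxo-6-oxabicyclo[3.1.0]hexan-1-yl]-2-methylbut-2-enoate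
Product: 17 methyl (E)-4-[(1S,4R,5S)-4-(TBS-oxy)-3-(TBS-oxymethyl)-2-(TMS-oxy)-6-oxabicyclo[3.1.0]hex-2-en-1-yl]-2-methylbut-2-enoate
Conditions: TMSOTf, Et3N, CH2Cl2, −20 to 0 °C; non-aqueous work-up, used crude
Reagents that add atoms: trimethylsilyl trifluoromethanesulfonate, C[Si](C)(C)OS(=O)(=O)C(F)(F)F
Why: Soft enolisation (silyl triflate activation of the carbonyl, amine deprotonation) gives the only possible enol ether, the tetrasubstituted C2–C3 one, without a metal enolate that could expel either β-silyloxy group.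

**Step 12**
Reactants: 17 methyl (E)-4-[(1S,4R,5S)-4-(TBS-oxy)-3-(TBS-oxymethyl)-2-(TMS-oxy)-6-oxabicyclo[3.1.0]hex-2-en-1-yl]-2-methylbut-2-enoate; 18 bromoform
Product: 21 methyl (E)-4-[(1S,5R,6S)-3-bromo-5-(TBS-oxy)-4-(TBS-oxymethyl)-2-oxo-7-oxabicyclo[4.1.0]hept-3-en-1-yl]-2-methylbut-2-enoate, via dibromocarbene 19 (not isolated), via dibromocyclopropane adduct 20 (not isolated)
Conditions: CHBr3 (2 equiv), KOtBu (2.2 equiv, added in portions), pentane, −30 °C to rt; pH 7 buffer quench
Reagents that add atoms: none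
Why: tert-Butoxide deprotonates bromoform and α-elimination gives dibromocarbene 19, which adds in a [2+1] sense to the C2–C3 siloxyalkene of 17 to give the 6,6-dibromo-1-siloxybicyclo[3.1.0]hexane 20; the endo bromide then ionises with disrotatory cyclopropyl-to-allyl opening pushed by the siloxy oxygen, and tert-butoxide takes the silyl group to leave the 2-bromoenone. This is the known dihalocarbene one-carbon ring expansion of cyclic silyl enol ethers to 2-halocycloalk-2-enones. The six-membered ring is not closed by a cyclisation; it arises from this electrocyclic opening of the fused three-membered ring, in which the shared bond breaks and the carbene carbon becomes the bromine-bearing C3 of 21, bonded to the carbonyl carbon and to the silyloxymethyl-bearing carbon. No stereocentre is created: the two transient cyclopropane centres are erased whichever face the carbene takes, and C1, C5 and C6 of 21 are untouched. The step needs chemoselective attack of the electrophilic carbene on the electron-rich tetrasubstituted siloxyalkene and not on the electron-poor enoate or the epoxide, which the large nucleophilicity gap should secure. It also needs a single direction of insertion, which is fixed because the quaternary epoxide carbon allows enolisation only towards the silyloxymethyl carbon and the siloxy group dictates which cyclopropane bond breaks.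

**Step 13**
Reactants: 22 hept-1-yne
Product: 23 (E)-tributyl(hept-1-enyl)stannane
Conditions: Bu3SnH, Pd2(dba)3 (cat.), Cy3P·HBF4, iPr2NEt, CH2Cl2, 0 °C
Reagents that add atoms: tributyltin hydride, CCCC[SnH](CCCC)CCCC
Why: Palladium-catalysed syn hydrostannation of a terminal alkyne; the bulky tricyclohexylphosphine ligand steers tin to the terminal carbon, so cis addition of Sn–H gives the (E)-1-stannylalkene.

**Step 14**
Reactants: 21 methyl (E)-4-[(1S,5R,6S)-3-bromo-5-(TBS-oxy)-4-(TBS-oxymethyl)-2-oxo-7-oxabicyclo[4.1.0]hept-3-en-1-yl]-2-methylbut-2-enoate; 23 (E)-tributyl(hept-1-enyl)stannane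
Product: 24 methyl (E)-4-[(1S,5R,6S)-5-(TBS-oxy)-4-(TBS-oxymethyl)-3-[(E)-hept-1-enyl]-2-oxo-7-oxabicyclo[4.1.0]hept-3-en-1-yl]-2-methylbut-2-enoate
Conditions: Pd(PPh3)4 (cat.), CuI (cat.), DMF, 60 °C
Reagents that add atoms: none
Why: Stille cross-coupling: zerovalent palladium inserts into the C–Br bond of the 2-bromoenone, CuI-assisted transmetalation from tin keeps the E geometry, and the neutral conditions are tolerated by the epoxide, silyl ethers and ester.

**Step 15**
Reactants: 24 methyl (E)-4-[(1S,5R,6S)-5-(TBS-oxy)-4-(TBS-oxymethyl)-3-[(E)-hept-1-enyl]-2-oxo-7-oxabicyclo[4.1.0]hept-3-en-1-yl]-2-methylbut-2-enoate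
Product: 26 (E)-4-[(1S,5R,6S)-5-(TBS-oxy)-4-(TBS-oxymethyl)-3-[(E)-hept-1-enyl]-2-oxo-7-oxabicyclo[4.1.0]hept-3-en-1-yl]-2-methylbut-2-enoic acid, via trimethylstannyl ester of 26 25 (not isolated)
Conditions: Me3SnOH, 1,2-dichloroethane, 70 °C; then cold dilute aq. HCl wash
Reagents that add atoms: trimethyltin hydroxide, C[Sn](C)(C)O
Why: Trimethyltin hydroxide ester hydrolysis (acyl transfer to a tin carboxylate, freed by the acid wash) runs near neutrality and spares the epoxy enone; with both hydroxyls still silylated no alkoxide can start a Payne rearrangement.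

**Step 16**
Reactants: 26 (E)-4-[(1S,5R,6S)-5-(TBS-oxy)-4-(TBS-oxymethyl)-3-[(E)-hept-1-enyl]-2-oxo-7-oxabicyclo[4.1.0]hept-3-en-1-yl]-2-methylbut-2-enoic acid
Product: 27 (E)-4-[(1S,5R,6S)-3-[(E)-hept-1-enyl]-5-hydroxy-4-(hydroxymethyl)-2-oxo-7-oxabicyclo[4.1.0]hept-3-en-1-yl]-2-methylbut-2-enoic acid
Conditions: HF·pyridine, pyridine, THF, 0 °C to rt
Reagents that add atoms: none
Why: Fluoride-driven desilylation with buffered HF–pyridine removes both silyl ethers; the epoxide is deactivated towards acid opening by the adjacent ketone, and the basic conditions of tetrabutylammonium fluoride are avoided.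

**Compound list**
1 | furfural (furan-2-carbaldehyde) | O=Cc1ccco1 | starting material
2 | allyl bromide (3-bromoprop-1-ene) | C=CCBr | starting material
3 | allylzinc bromide | C=CC[Zn]Br | intermediate (not isolated)
4 | (±)-1-(furan-2-yl)but-3-en-1-ol | OC(CC=C)c1ccco1 | intermediate
5 | (±)-trans-4-hydroxy-5-(prop-2-enyl)cyclopent-2-en-1-one (racemic, relative configuration shown) | O=C1C=C[C@@H](O)[C@@H]1CC=C | intermediate
6 | (±)-4-hydroxy-2-(prop-2-enyl)cyclopent-2-en-1-one | O=C1CC(O)C=C1CC=C | intermediate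
7 | (1R)-4-oxo-3-(prop-2-enyl)cyclopent-2-en-1-yl acetate | O=C1C[C@@H](OC(C)=O)C=C1CC=C | intermediate
8 | (4R)-4-hydroxy-2-(prop-2-enyl)cyclopent-2-en-1-one | O=C1C[C@@H](O)C=C1CC=C | intermediate
9 | (4R)-4-(tert-butyldimethylsilyloxy)-2-(prop-2-enyl)cyclopent-2-en-1-one | O=C1C[C@@H](O[Si](C)(C)C(C)(C)C)C=C1CC=C | intermediate
10 | methyl methacrylate | C=C(C)C(=O)OC | starting material
11 | methyl (E)-4-[(3R)-3-(tert-butyldimethylsilyloxy)-5-oxocyclopent-1-en-1-yl]-2-methylbut-2-enoate | O=C1C[C@@H](O[Si](C)(C)C(C)(C)C)C=C1C/C=C(\C)C(=O)OC | intermediate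
12 | methyl (E)-4-[(1S,4R,5S)-4-(tert-butyldimethylsilyloxy)-2-oxo-6-oxabicyclo[3.1.0]hexan-1-yl]-2-methylbut-2-enoate (epoxide trans to the silyloxy group) | C1[C@@H](O[Si](C)(C)C(C)(C)C)[C@@H]2O[C@]2(C/C=C(\C)C(=O)OC)C1=O | intermediate
13 | formaldehyde (monomer, from paraformaldehyde) | C=O | starting material
14 | lithium enolate of 12 (C2–C3 enolate) | C1[C@@H](O[Si](C)(C)C(C)(C)C)[C@@H]2O[C@]2(C/C=C(\C)C(=O)OC)C=1O[Li] | intermediate (not isolated)
15 | methyl (E)-4-[(1S,3R,4R,5S)-4-(tert-butyldimethylsilyloxy)-3-(hydroxymethyl)-2-oxo-6-oxabicyclo[3.1.0]hexan-1-yl]-2-methylbut-2-enoate | [C@@H]1(CO)[C@@H](O[Si](C)(C)C(C)(C)C)[C@@H]2O[C@]2(C/C=C(\C)C(=O)OC)C1=O | intermediate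
16 | methyl (E)-4-[(1S,3R,4R,5S)-4-(tert-butyldimethylsilyloxy)-3-(tert-butyldimethylsilyloxymethyl)-2-oxo-6-oxabicyclo[3.1.0]hexan-1-yl]-2-methylbut-2-enoate | [C@@H]1(CO[Si](C)(C)C(C)(C)C)[C@@H](O[Si](C)(C)C(C)(C)C)[C@@H]2O[C@]2(C/C=C(\C)C(=O)OC)C1=O | intermediate
17 | methyl (E)-4-[(1S,4R,5S)-4-(tert-butyldimethylsilyloxy)-3-(tert-butyldimethylsilyloxymethyl)-2-(trimethylsilyloxy)-6-oxabicyclo[3.1.0]hex-2-en-1-yl]-2-methylbut-2-enoate | C1(CO[Si](C)(C)C(C)(C)C)[C@@H](O[Si](C)(C)C(C)(C)C)[C@@H]2O[C@]2(C/C=C(\C)C(=O)OC)C=1O[Si](C)(C)C | intermediate (key-step precursor)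
18 | bromoform | BrC(Br)Br | starting material
19 | dibromocarbene | Br[C]Br | intermediate (not isolated)
20 | dibromocyclopropane adduct of 17 (6,6-dibromo-1-trimethylsilyloxybicyclo[3.1.0]hexane core fused to the epoxide; face of carbene addition undefined and without consequence) | BrC1(Br)C2(CO[Si](C)(C)C(C)(C)C)[C@@H](O[Si](C)(C)C(C)(C)C)[C@@H]3O[C@]3(C/C=C(\C)C(=O)OC)C12O[Si](C)(C)C | intermediate (not isolated)
21 | methyl (E)-4-[(1S,5R,6S)-3-bromo-5-(tert-butyldimethylsilyloxy)-4-(tert-butyldimethylsilyloxymethyl)-2-oxo-7-oxabicyclo[4.1.0]hept-3-en-1-yl]-2-methylbut-2-enoate | BrC1=C(CO[Si](C)(C)C(C)(C)C)[C@@H](O[Si](C)(C)C(C)(C)C)[C@@H]2O[C@]2(C/C=C(\C)C(=O)OC)C1=O | intermediate (key-step product)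
22 | hept-1-yne | CCCCCC#C | starting material
23 | (E)-tributyl(hept-1-enyl)stannane | CCCCC/C=C/[Sn](CCCC)(CCCC)CCCC | intermediate
24 | methyl (E)-4-[(1S,5R,6S)-5-(tert-butyldimethylsilyloxy)-4-(tert-butyldimethylsilyloxymethyl)-3-[(E)-hept-1-enyl]-2-oxo-7-oxabicyclo[4.1.0]hept-3-en-1-yl]-2-methylbut-2-enoate | CCCCC/C=C/C1=C(CO[Si](C)(C)C(C)(C)C)[C@@H](O[Si](C)(C)C(C)(C)C)[C@@H]2O[C@]2(C/C=C(\C)C(=O)OC)C1=O | intermediate
25 | trimethylstannyl ester of acid 26 | CCCCC/C=C/C1=C(CO[Si](C)(C)C(C)(C)C)[C@@H](O[Si](C)(C)C(C)(C)C)[C@@H]2O[C@]2(C/C=C(\C)C(=O)O[Sn](C)(C)C)C1=O | intermediate (not isolated)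
26 | (E)-4-[(1S,5R,6S)-5-(tert-butyldimethylsilyloxy)-4-(tert-butyldimethylsilyloxymethyl)-3-[(E)-hept-1-enyl]-2-oxo-7-oxabicyclo[4.1.0]hept-3-en-1-yl]-2-methylbut-2-enoic acid | CCCCC/C=C/C1=C(CO[Si](C)(C)C(C)(C)C)[C@@H](O[Si](C)(C)C(C)(C)C)[C@@H]2O[C@]2(C/C=C(\C)C(=O)O)C1=O | intermediate
27 | (E)-4-[(1S,5R,6S)-3-[(E)-hept-1-enyl]-5-hydroxy-4-(hydroxymethyl)-2-oxo-7-oxabicyclo[4.1.0]hept-3-en-1-yl]-2-methylbut-2-enoic acid (CNP0332048.4) | CCCCC/C=C/C1=C(CO)[C@@H](O)[C@@H]2O[C@]2(C/C=C(\C)C(=O)O)C1=O | target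

**Step count**
Total: 16 steps. Longest linear sequence: 15 steps (steps 1–12 and 14–16); step 13 is a one-step side branch.

**Steps most likely to fail**

Step 12 (ring expansion). Three processes could compete: tert-butoxide may cleave the trimethylsilyl enol ether to a potassium enolate that expels a β-silyloxide; the silyl bromide set free in the ring opening may open the epoxide before it is scavenged; and residual base may deprotonate the γ-position of the product. The fallback sets out from 17 and inserts the carbon without base or bromide. Cyclopropanation of the enol ether with Et2Zn and CH2I2 in CH2Cl2 at 0 °C should give the siloxycyclopropane F1. Oxidative opening with FeCl3 in DMF at 0 °C (Ito–Saegusa ring expansion) would give the ring-enlarged β-chloro ketone F2, and NaOAc in MeOH would eliminate HCl to the 2-unsubstituted cyclohexenone F3. Addition of Br2 in CH2Cl2 at −20 °C to the ring enone would give the dibromide F4, and Et3N in the same flask would remove HBr, so that the route is rejoined at 21.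

Step 9 (formaldehyde aldol). The lithium enolate may lose the C4 silyloxide by E1cB elimination before it meets the electrophile, or monomeric formaldehyde may polymerise and leave the conversion low. The fallback sets out from 12 and avoids a metal enolate. TMSOTf and Et3N in CH2Cl2 would give the trisubstituted trimethylsilyl enol ether F5. A Mukaiyama aldol of F5 with aqueous formaldehyde catalysed by Yb(OTf)3 in THF/H2O at rt would deliver the hydroxymethyl ketone, rejoining the route at 15.

Step 14 (Stille coupling). Transmetalation from tin to the hindered, tetrasubstituted 2-bromoenone may be slow, so that protodebromination or stannane homocoupling takes over. The fallback sets out from 22 and 21 and changes the nucleophile to boron. Hydroboration of hept-1-yne with pinacolborane and catalytic Cp2Zr(H)Cl would give (E)-hept-1-enylboronic acid pinacol ester F6. Suzuki–Miyaura coupling of F6 with 21 using Pd(dppf)Cl2, AsPh3 and Cs2CO3 in DMF/THF/H2O at rt would form the same C–C bond, rejoining the route at 24.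

**Further compounds**
F1 | step 12 | siloxycyclopropane: CH2 adduct across the enol ether bond of 17 (1-trimethylsilyloxybicyclo[3.1.0]hexane core fused to the epoxide) | C1C2(CO[Si](C)(C)C(C)(C)C)[C@@H](O[Si](C)(C)C(C)(C)C)[C@@H]3O[C@]3(C/C=C(\C)C(=O)OC)C12O[Si](C)(C)C
F2 | step 12 | β-chloro ketone: methyl (E)-4-[(1S,5S,6S)-4-chloro-5-(tert-butyldimethylsilyloxy)-4-(tert-butyldimethylsilyloxymethyl)-2-oxo-7-oxabicyclo[4.1.0]heptan-1-yl]-2-methylbut-2-enoate (C4 configuration undefined) | C1C(Cl)(CO[Si](C)(C)C(C)(C)C)[C@@H](O[Si](C)(C)C(C)(C)C)[C@@H]2O[C@]2(C/C=C(\C)C(=O)OC)C1=O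
F3 | step 12 | enone: methyl (E)-4-[(1S,5R,6S)-5-(tert-butyldimethylsilyloxy)-4-(tert-butyldimethylsilyloxymethyl)-2-oxo-7-oxabicyclo[4.1.0]hept-3-en-1-yl]-2-methylbut-2-enoate | C1=C(CO[Si](C)(C)C(C)(C)C)[C@@H](O[Si](C)(C)C(C)(C)C)[C@@H]2O[C@]2(C/C=C(\C)C(=O)OC)C1=O
F4 | step 12 | dibromide: 3,4-dibromo adduct of F3 (new centres undefined) | BrC1C(Br)(CO[Si](C)(C)C(C)(C)C)[C@@H](O[Si](C)(C)C(C)(C)C)[C@@H]2O[C@]2(C/C=C(\C)C(=O)OC)C1=O
F5 | step 9 | trimethylsilyl enol ether of 12: methyl (E)-4-[(1S,4R,5S)-4-(tert-butyldimethylsilyloxy)-2-(trimethylsilyloxy)-6-oxabicyclo[3.1.0]hex-2-en-1-yl]-2-methylbut-2-enoate | C1[C@@H](O[Si](C)(C)C(C)(C)C)[C@@H]2O[C@]2(C/C=C(\C)C(=O)OC)C=1O[Si](C)(C)C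
F6 | step 14 | (E)-2-(hept-1-enyl)-4,4,5,5-tetramethyl-1,3,2-dioxaborolane | CCCCC/C=C/B1OC(C)(C)C(C)(C)O1
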